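The synthesis rests on cutting the bond between the ketone carbon and its syringyl ring. On the tetrahydrofuran ring (O1, C2 to C5) the C3 hydroxymethyl group and the C4 acyl carbon are cis, so together they are a ring-opened gamma-lactone. The key-step precursor is therefore the cis-fused bicyclic lactone 10, which already carries C2, C3 and C4. Aryllithium 13 adds to its carbonyl carbon. One operation joins the halves, opens the temporary ring and releases ketone and primary alcohol, and the cis geometry stays locked until the quench. Lactone 10 comes from an L-proline cross-aldol, a Mitsunobu inversion with formic acid, and transfer of that formyl carbon to C4, where it becomes C5.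

Key step: step 7

Assumption: keto alcohols 15 and 16 may equilibrate with their bicyclic hemiketals and are drawn in the open form, as in the target.
Abbreviation: Ar = 4-(tert-butyldimethylsilyloxy)-3,5-dimethoxyphenyl. O1 and C2 to C5 are the ring atoms of the target tetrahydrofuran (C2 aryl, C3 hydroxymethyl, C4 aroyl).

Step 1
Reactants: 1 syringaldehyde (4-hydroxy-3,5-dimethoxybenzaldehyde)
Product: 2 4-(tert-butyldimethylsilyloxy)-3,5-dimethoxybenzaldehyde
Conditions: TBSCl, imidazole, DMF, rt
Reagents that add atoms: tert-butyldimethylsilyl chloride (TBSCl), C[Si](C)(Cl)C(C)(C)C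
Why: Imidazole-promoted O-silylation of the phenol removes the acidic proton before the enolate and aryllithium steps, and the aryl silyl ether leaves cleanly with fluoride at the end.

Step 2
Reactants: 2 4-(tert-butyldimethylsilyloxy)-3,5-dimethoxybenzaldehyde, 3 methyl 4-oxobutanoate
Product: 6 (4R)-4-[(R)-Ar(hydroxy)methyl]dihydrofuran-2(3H)-one, via aldol aldehyde 4 (not isolated), via diol ester 5 (not isolated)
Conditions: L-proline (30 mol %), DMF, 4 °C, slow addition of 3; then MeOH, NaBH4, 0 °C; aq NH4Cl
Reagents that add atoms: none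
Why: Proline-catalysed direct cross-aldol reaction (enamine catalysis) of enolisable 3 with non-enolisable 2, in which the (E)-enamine of L-proline attacks the hydrogen-bonded aldehyde through a chair-like transition state and sets the future C3 in its final (R) sense with the carbinol carbon anti to it, after which borohydride reduction of the formyl group lets the primary alcohol close the lactone on the methyl ester faster than the hindered benzylic alcohol can.

Step 3
Reactants: 6 (4R)-4-[(R)-Ar(hydroxy)methyl]dihydrofuran-2(3H)-one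
Product: 7 (S)-Ar[(3R)-5-oxotetrahydrofuran-3-yl]methyl formate
Conditions: HCO2H, PPh3, DIAD, THF, 0 °C to rt
Reagents that add atoms: formic acid, O=CO
Why: Mitsunobu reaction in which SN2 displacement of the benzylic oxyphosphonium ion by formate inverts the carbinol carbon to the (S) configuration of C2 and at the same time places on O1 the carbon that will become C5.

Step 4
Reactants: 7 (S)-Ar[(3R)-5-oxotetrahydrofuran-3-yl]methyl formate
Product: 9 (3aR,4S)-4-Ar-3a,4-dihydro-1H,3H-furo[3,4-c]furan-1-one, via formyl lactone 8 (not isolated)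
Conditions: LiN(SiMe3)2 (1.2 equiv), THF, −78 to −40 °C; AcOH; then catalytic PPTS, 4 Å molecular sieves, CH2Cl2, rt
Reagents that add atoms: none
Why: Intramolecular Claisen condensation (O-to-C acyl transfer of the Baker–Venkataraman type) in which the lactone enolate attacks the neighbouring formate in a 5-exo-trig mode, the stabilised formyl enolate so formed shields the lactone from translactonisation, and under mild acid the freed benzylic hydroxyl adds to the formyl group and loses water to give the beta-alkoxyacrylate ring with the C2–O1 bond, and so the C2 configuration, untouched.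

Step 5
Reactants: 9 (3aR,4S)-4-Ar-3a,4-dihydro-1H,3H-furo[3,4-c]furan-1-one
Product: 10 (3aR,4S,6aR)-4-Ar-tetrahydro-1H,3H-furo[3,4-c]furan-1-one
Conditions: H2 (4 atm), 5% Rh on Al2O3, EtOAc, rt
Reagents that add atoms: none
Why: Heterogeneous catalytic hydrogenation of a beta-alkoxyacrylate in which syn delivery of hydrogen to the convex face, the face of the C3 hydrogen, sets C4 (position 6a) as the only strain-free cis ring fusion, and rhodium is chosen over palladium because it has little tendency to cleave the benzylic C2–O1 bond.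

Step 6
Reactants: 11 4-bromo-2,6-dimethoxyphenol
Product: 12 (4-bromo-2,6-dimethoxyphenoxy)(tert-butyl)dimethylsilane
Conditions: TBSCl, imidazole, DMF, rt
Reagents that add atoms: tert-butyldimethylsilyl chloride (TBSCl), C[Si](C)(Cl)C(C)(C)C
Why: Imidazole-promoted O-silylation masks the phenol so that the later bromine–lithium exchange gives a soluble monolithiated arene.

Step 7
Reactants: 12 (4-bromo-2,6-dimethoxyphenoxy)(tert-butyl)dimethylsilane, 10 (3aR,4S,6aR)-4-Ar-tetrahydro-1H,3H-furo[3,4-c]furan-1-one
Product: 15 [(3R,4R,5S)-5-Ar-4-(hydroxymethyl)tetrahydrofuran-3-yl](Ar)methanone (bis-TBS ciwujiatone), via aryllithium 13 (not isolated), via lithium hemiketal alkoxide 14 (not isolated)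
Conditions: 12 (1.3 equiv), n-BuLi (1.25 equiv), THF, −78 °C; then 10 in THF, −78 °C; AcOH in THF at −78 °C
Reagents that add atoms: none
Why: Bromine–lithium exchange turns 12 into aryllithium 13, whose carbanionic ring carbon attacks the lactone carbonyl carbon of 10 to give the tetrahedral lithium alkoxide 14, and protonation lets the hemiketal open to the aryl ketone at C4 and the free hydroxymethyl group at C3. The closest known reaction type is the single addition of an aryllithium to a gamma-lactone that stops at the lactol stage, a standard way to aryl ketones and aryl hemiketals. No ring is closed, the temporary lactone ring is the one that opens, and no new stereocentre remains because the hemiketal carbon of 14 ends as the planar carbonyl carbon. C2, C3 and C4 come unchanged from 10, and the cis relation of C3 and C4 is held by the bicyclic frame of 14 as long as base is present. The step needs mono-addition and no epimerisation at C4: 14 does not collapse to the ketone at −78 °C, so 13 never meets a ketone, and the cold acetic acid quench removes all base before the ketone appears. Competing deprotonation of 10 at C4 costs only conversion, since the enolate can reprotonate only to the cis-fused lactone.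

Step 8
Reactants: 15 bis-TBS ciwujiatone
Product: 16 ciwujiatone, [(3R,4R,5S)-5-(4-hydroxy-3,5-dimethoxyphenyl)-4-(hydroxymethyl)tetrahydrofuran-3-yl](4-hydroxy-3,5-dimethoxyphenyl)methanone
Conditions: TBAF (2.5 equiv), AcOH (3 equiv), THF, 0 °C
Reagents that add atoms: none
Why: Fluoride-driven cleavage of both aryl silyl ethers, buffered with acetic acid so that no basic fluoride or phenoxide can epimerise the ketone alpha carbon C4 or open the beta-alkoxy ketone.

Compound list
1 | syringaldehyde | COc1cc(C=O)cc(OC)c1O | starting material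
2 | 4-(tert-butyldimethylsilyloxy)-3,5-dimethoxybenzaldehyde | COc1cc(C=O)cc(OC)c1O[Si](C)(C)C(C)(C)C | intermediate
3 | methyl 4-oxobutanoate | COC(=O)CCC=O | starting material
4 | methyl (3S,4R)-3-formyl-4-hydroxy-4-Ar-butanoate (aldol aldehyde) | COC(=O)C[C@H](C=O)[C@@H](O)c1cc(OC)c(O[Si](C)(C)C(C)(C)C)c(OC)c1 | intermediate
5 | methyl (3R,4R)-4-hydroxy-3-(hydroxymethyl)-4-Ar-butanoate (diol ester) | COC(=O)C[C@H](CO)[C@@H](O)c1cc(OC)c(O[Si](C)(C)C(C)(C)C)c(OC)c1 | intermediate
6 | (4R)-4-[(R)-Ar(hydroxy)methyl]dihydrofuran-2(3H)-one | O=C1C[C@H](CO1)[C@@H](O)c2cc(OC)c(O[Si](C)(C)C(C)(C)C)c(OC)c2 | intermediate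
7 | (S)-Ar[(3R)-5-oxotetrahydrofuran-3-yl]methyl formate | O=C1C[C@H](CO1)[C@H](OC=O)c2cc(OC)c(O[Si](C)(C)C(C)(C)C)c(OC)c2 | intermediate
8 | (4R)-4-[(S)-Ar(hydroxy)methyl]-2-oxotetrahydrofuran-3-carbaldehyde (formyl lactone, enolised at position 3) | O=CC1C(=O)OC[C@@H]1[C@H](O)c2cc(OC)c(O[Si](C)(C)C(C)(C)C)c(OC)c2 | intermediate
9 | (3aR,4S)-4-Ar-3a,4-dihydro-1H,3H-furo[3,4-c]furan-1-one | O=C1OC[C@H]2C1=CO[C@@H]2c3cc(OC)c(O[Si](C)(C)C(C)(C)C)c(OC)c3 | intermediate
10 | (3aR,4S,6aR)-4-Ar-tetrahydro-1H,3H-furo[3,4-c]furan-1-one | O=C1OC[C@H]2[C@@H]1CO[C@@H]2c3cc(OC)c(O[Si](C)(C)C(C)(C)C)c(OC)c3 | intermediate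
11 | 4-bromo-2,6-dimethoxyphenol | COc1cc(Br)cc(OC)c1O | starting material
12 | (4-bromo-2,6-dimethoxyphenoxy)(tert-butyl)dimethylsilane | COc1cc(Br)cc(OC)c1O[Si](C)(C)C(C)(C)C | intermediate
13 | 4-(tert-butyldimethylsilyloxy)-3,5-dimethoxyphenyllithium | [Li]c1cc(OC)c(O[Si](C)(C)C(C)(C)C)c(OC)c1 | intermediate
14 | lithium (3aR,4S,6aR)-1,4-di-Ar-tetrahydro-1H,3H-furo[3,4-c]furan-1-olate | [Li]OC1(c3cc(OC)c(O[Si](C)(C)C(C)(C)C)c(OC)c3)OC[C@H]2[C@@H]1CO[C@@H]2c4cc(OC)c(O[Si](C)(C)C(C)(C)C)c(OC)c4 | intermediate
15 | [(3R,4R,5S)-5-Ar-4-(hydroxymethyl)tetrahydrofuran-3-yl](Ar)methanone | COc1cc(C(=O)[C@H]2CO[C@H](c3cc(OC)c(O[Si](C)(C)C(C)(C)C)c(OC)c3)[C@H]2CO)cc(OC)c1O[Si](C)(C)C(C)(C)C | intermediate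
16 | ciwujiatone | COc1cc(C(=O)[C@H]2CO[C@H](c3cc(OC)c(O)c(OC)c3)[C@H]2CO)cc(OC)c1O | target

Total step count: 8. Longest linear sequence: 7 steps (1, 2, 3, 4, 5, 7, 8).

Steps most likely to fail

Step 4 (formyl transfer).
- **Risk:** The amide base may add to the very electrophilic formate carbonyl instead of deprotonating the lactone. The benzylic alkoxide freed in that way may then migrate onto the lactone carbonyl.
- **Fallback:** It sets out from 7 and comes back at 9. Heating 7 with tert-butoxybis(dimethylamino)methane in toluene condenses the reagent with the lactone alpha-methylene group without strong base. The liberated dimethylamine removes the formate, and the product is the enaminone alcohol F1. Catalytic PPTS in CH2Cl2 then lets the benzylic hydroxyl replace dimethylamine by addition and elimination, which closes 9.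

Step 3 (Mitsunobu inversion).
- **Risk:** The electron-rich benzylic oxyphosphonium ion may ionise, which erodes the inversion, or it may eliminate towards the styrene.
- **Fallback:** It sets out from 6 and comes back at 7. Dess–Martin periodinane in CH2Cl2 oxidises 6 to the aryl ketone F2. Reduction with BH3·SMe2 and (R)-2-methyl-CBS-oxazaborolidine sets the (S) carbinol under catalyst control and gives the syn alcohol F3. Acetic formic anhydride and pyridine convert it into 7.

Step 7 (key step).
- **Risk:** The lactone may be deprotonated instead of attacked, or the tetrahedral alkoxide may collapse early and take up a second aryllithium.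
- **Fallback:** It sets out from 10 and comes back at 15. i-Bu2AlH in toluene at −78 °C reduces 10 to the lactol F4. Two equivalents of 13 add to its open hydroxy aldehyde form and make the same carbon–carbon bond at the alcohol level, giving the diol F5. MnO2 in CH2Cl2 oxidises only the benzylic secondary alcohol and gives 15.

Further compounds
F1 | step 4 | (4R)-3-(dimethylaminomethylene)-4-[(S)-Ar(hydroxy)methyl]dihydrofuran-2(3H)-one | CN(C)C=C1C(=O)OC[C@@H]1[C@H](O)c2cc(OC)c(O[Si](C)(C)C(C)(C)C)c(OC)c2
F2 | step 3 | (4R)-4-[4-(tert-butyldimethylsilyloxy)-3,5-dimethoxybenzoyl]dihydrofuran-2(3H)-one | O=C1C[C@H](CO1)C(=O)c2cc(OC)c(O[Si](C)(C)C(C)(C)C)c(OC)c2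
F3 | step 3 | (4R)-4-[(S)-Ar(hydroxy)methyl]dihydrofuran-2(3H)-one | O=C1C[C@H](CO1)[C@H](O)c2cc(OC)c(O[Si](C)(C)C(C)(C)C)c(OC)c2
F4 | step 7 | (3aR,4S,6aR)-4-Ar-tetrahydro-1H,3H-furo[3,4-c]furan-1-ol | OC1OC[C@H]2[C@@H]1CO[C@@H]2c3cc(OC)c(O[Si](C)(C)C(C)(C)C)c(OC)c3
F5 | step 7 | Ar[(3R,4R,5S)-5-Ar-4-(hydroxymethyl)tetrahydrofuran-3-yl]methanol | COc1cc(C(O)[C@H]2CO[C@H](c3cc(OC)c(O[Si](C)(C)C(C)(C)C)c(OC)c3)[C@H]2CO)cc(OC)c1O[Si](C)(C)C(C)(C)C
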